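**Retrosynthetic overview**
1. Target ⇒ one ring bond, C1–C2. The ketone carbon C2 becomes the carbonyl of a 3‑acetoxy‑4‑methylbutenolide that carries the whole C6–C11 chain. Forward, the C1=C7 alkene attacks this acyl carbon (the farnesyl→bisabolyl 1,6‑closure at the acid oxidation level) and the lactone oxygen is released as the free C5–OH.
2. Seco‑butenolide ⇒ angelic acid + C8 alcohol ⇒ prenyl end by cross‑metathesis, C8 by Keck allylation, the (E)‑trisubstituted alkene by cross‑metathesis of a 5‑allylbutenolide with methacrolein.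
3. 5‑Allylbutenolide ⇒ Negishi methylation of a tetronate sulfonate ⇒ Dieckmann closure ⇒ methyl (R)‑glycidate (source of C5), vinyl Grignard reagent, acetoxyacetyl chloride.
4. Ring order: the butenolide (step 2) is made first and serves as Z‑geometry lock and as protecting group for C5–OH; the six‑membered ring is formed last (step 8) as the butenolide opens.

Assumption: atom labels follow bisabolane numbering (ring C1–C6 with C2 the ketone carbon and C5 the carbinol, side chain C7–C11; C5 is also C5 of the butenolide), and methyl (R)‑glycidate and angelic acid are bought.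

**Route**

Step 1
Reactants: 1 methyl (2R)-oxirane-2-carboxylate; 2 vinylmagnesium bromide; 3 acetoxyacetyl chloride
Product: 5 methyl (2R)-2-[(acetoxyacetyl)oxy]pent-4-enoate, via bromomagnesium alkoxide 4 (not isolated)
Conditions: CH2=CHMgBr (1.1 equiv), CuI (10 mol%), THF, −40 °C; then AcOCH2COCl (1.3 equiv), −40 → 0 °C
Reagents that add atoms: vinylmagnesium bromide, C=C[Mg]Br; acetoxyacetyl chloride, CC(=O)OCC(Cl)=O
Why: Copper‑catalysed SN2 opening of the epoxide by the Grignard reagent (organocuprate epoxide opening) takes place at the unsubstituted carbon, so the C–O stereocenter of 1 is carried over unchanged, and the magnesium alkoxide is O‑acylated in the same flask.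

Step 2
Reactants: 5 methyl (2R)-2-[(acetoxyacetyl)oxy]pent-4-enoate; 6 p-toluenesulfonyl chloride
Product: 8 (5R)-3-acetoxy-5-allyl-4-(tosyloxy)furan-2(5H)-one, via lithium tetronate 7 (not isolated)
Conditions: LiN(SiMe3)2 (2.1 equiv), THF, −78 °C; then TsCl (2.2 equiv), −78 → 0 °C
Reagents that add atoms: p-toluenesulfonyl chloride, Cc1ccc(cc1)S(Cl)(=O)=O
Why: Lacey–Dieckmann (intramolecular Claisen) condensation: the more acidic acetoxyacetate CH2 is enolised and closes the five‑membered ring onto the methyl ester without touching the C5–O stereocenter, the acetyl group stays on the less acidic enol oxygen, and the tetronate oxygen is sulfonylated in situ.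

Step 3
Reactants: 8 (5R)-3-acetoxy-5-allyl-4-(tosyloxy)furan-2(5H)-one; 9 methylzinc chloride
Product: 10 (5R)-3-acetoxy-5-allyl-4-methylfuran-2(5H)-one
Conditions: MeZnCl (1.5 equiv), Pd(PPh3)4 (5 mol%), THF, 50 °C
Reagents that add atoms: methylzinc chloride, C[Zn]Cl
Why: Negishi cross‑coupling (oxidative addition of zerovalent palladium into the vinylogous sulfonate, transmetalation from zinc, reductive elimination) replaces OTs by methyl; the organozinc is too weakly basic to touch the enol acetate or the acidic C5–H, and no stereocenter is formed.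

Step 4
Reactants: 10 (5R)-3-acetoxy-5-allyl-4-methylfuran-2(5H)-one; 11 methacrolein
Product: 12 (5R)-3-acetoxy-4-methyl-5-[(2E)-3-methyl-4-oxobut-2-en-1-yl]furan-2(5H)-one
Conditions: methacrolein (8 equiv), second-generation Hoveyda–Grubbs catalyst (5 mol%), CH2Cl2, 40 °C
Reagents that add atoms: methacrolein, CC(=C)C=O
Why: Olefin cross‑metathesis of the terminal alkene with excess methacrolein gives the conjugated trisubstituted enal as the E isomer under thermodynamic control (chain trans to the formyl group); the tetrasubstituted, electron‑poor butenolide alkene is inert.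

Step 5
Reactants: 12 (5R)-3-acetoxy-4-methyl-5-[(2E)-3-methyl-4-oxobut-2-en-1-yl]furan-2(5H)-one; 13 allyltributylstannane
Product: 15 (5R)-3-acetoxy-5-[(2E,4S)-4-hydroxy-3-methylhepta-2,6-dien-1-yl]-4-methylfuran-2(5H)-one, via tributylstannyl ether 14 (not isolated)
Conditions: allylSnBu3 (1.5 equiv), (S)-BINOL (20 mol%), Ti(OiPr)4 (10 mol%), 4 Å MS, CH2Cl2, −20 °C; aq. NaHCO3
Reagents that add atoms: allyltributylstannane, C=CC[Sn](CCCC)(CCCC)CCCC
Why: Keck asymmetric allylation: the (S)-BINOL–Ti(OiPr)4 Lewis acid delivers allyl to the Si face of the aldehyde (the sense that gives (S)-1-phenylbut-3-en-1-ol from benzaldehyde), setting C8 as S under catalyst control since the butenolide stereocenter is remote, and the neutral conditions spare the base‑sensitive butenolide.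

Step 6
Reactants: 15 (5R)-3-acetoxy-5-[(2E,4S)-4-hydroxy-3-methylhepta-2,6-dien-1-yl]-4-methylfuran-2(5H)-one; 16 2-methyl-2-butene
Product: 17 (5R)-3-acetoxy-5-[(2E,4S)-4-hydroxy-3,7-dimethylocta-2,6-dien-1-yl]-4-methylfuran-2(5H)-one
Conditions: 2-methyl-2-butene (30 equiv), second-generation Grubbs catalyst (5 mol%), CH2Cl2, 40 °C
Reagents that add atoms: 2-methyl-2-butene, CC=C(C)C
Why: Olefin cross‑metathesis with excess 2‑methyl‑2‑butene turns the terminal vinyl group into the prenyl terminus; the trisubstituted alkene, the free alcohol and the butenolide are spectators and no stereocenter is touched.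

Step 7
Reactants: 17 (5R)-3-acetoxy-5-[(2E,4S)-4-hydroxy-3,7-dimethylocta-2,6-dien-1-yl]-4-methylfuran-2(5H)-one; 18 angelic acid
Product: 19 (5R)-3-acetoxy-5-[(2E,4S)-3,7-dimethyl-4-{[(2Z)-2-methylbut-2-enoyl]oxy}octa-2,6-dien-1-yl]-4-methylfuran-2(5H)-one
Conditions: angelic acid (3 equiv), 2,4,6-Cl3C6H2COCl (3 equiv), Et3N (3 equiv), toluene, 23 °C, filter; then 17, toluene, 75 °C
Reagents that add atoms: angelic acid, C/C=C(/C)C(O)=O
Why: Yamaguchi‑type mixed‑anhydride esterification, run without a nucleophilic catalyst and without free amine, acylates the C8 hydroxyl with retention, keeps the Z geometry of the angelate (no addition–elimination path to the tiglate) and avoids base at the acidic butenolide C5–H.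

Step 8
Reactants: 19 (5R)-3-acetoxy-5-[(2E,4S)-3,7-dimethyl-4-{[(2Z)-2-methylbut-2-enoyl]oxy}octa-2,6-dien-1-yl]-4-methylfuran-2(5H)-one
Product: 21 (4R,6E)-2-acetoxy-4-hydroxy-3-methyl-6-{(3S)-6-methyl-3-[(2Z)-2-methylbut-2-enoyloxy]hept-5-en-2-ylidene}cyclohex-2-en-1-one, via aluminium alkoxide 20 (not isolated)
Conditions: Me2AlCl (3 equiv), CH2Cl2, −78 → 0 °C; aq. KNaC4H4O6
Reagents that add atoms: none
Why: Proposed new method: a Lewis‑acid‑mediated intramolecular acyl transfer from the lactone oxygen to an alkene carbon (an acyl‑ene, or interrupted Prins, cyclisation) that repeats the farnesyl→bisabolyl 1,6‑closure at the acyl oxidation level. Me2AlCl on the butenolide carbonyl makes C2 electrophilic; the trisubstituted alkene, held five atoms away by the Z‑locked lactone, attacks it through the 7‑oxabicyclo[2.2.1]heptene geometry known from furan–alkene cycloadducts; the strained tetrahedral adduct collapses by C–O cleavage to the ketone and an aluminium alkoxide (the C5–O bond is never broken, so C5 stays R); and the C1–H, now flanked by the ketone and the tertiary C7 cation, is removed by an Al–CH3 group as methane, which makes the isomerisation irreversible and gives the conjugated enone. The E geometry puts the bulky C8 substituent on the ring‑CH2 side, away from the carbonyl oxygen, which is the lower‑strain arrangement, and C8 is not involved. The closest known reactions are Me2AlCl‑promoted carbonyl‑ene and Prins cyclisations of aldehydes and ketones, the anhydride‑mediated cyclisation of geranic acid to piperitenone, and Kondakov‑type acylation of alkenes.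

**Compound list**
1 | methyl (2R)-oxirane-2-carboxylate (methyl (R)-glycidate) | COC(=O)[C@H]1CO1 | starting material
2 | vinylmagnesium bromide | C=C[Mg]Br | starting material
3 | acetoxyacetyl chloride | CC(=O)OCC(Cl)=O | starting material
4 | bromomagnesium (2R)-1-methoxy-1-oxopent-4-en-2-olate | COC(=O)[C@@H](CC=C)O[Mg]Br | intermediate
5 | methyl (2R)-2-[(acetoxyacetyl)oxy]pent-4-enoate | COC(=O)[C@@H](CC=C)OC(=O)COC(C)=O | intermediate
6 | p-toluenesulfonyl chloride | Cc1ccc(cc1)S(Cl)(=O)=O | starting material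
7 | lithium (2R)-4-acetoxy-5-oxo-2-(prop-2-en-1-yl)-2,5-dihydrofuran-3-olate | C=CC[C@H]1OC(=O)C(OC(C)=O)=C1[O-].[Li+] | intermediate
8 | (5R)-3-acetoxy-5-allyl-4-(tosyloxy)furan-2(5H)-one | C=CC[C@H]1OC(=O)C(OC(C)=O)=C1OS(=O)(=O)c1ccc(C)cc1 | intermediate
9 | methylzinc chloride | C[Zn]Cl | starting material
10 | (5R)-3-acetoxy-5-allyl-4-methylfuran-2(5H)-one | C=CC[C@H]1OC(=O)C(OC(C)=O)=C1C | intermediate
11 | methacrolein | CC(=C)C=O | starting material
12 | (5R)-3-acetoxy-4-methyl-5-[(2E)-3-methyl-4-oxobut-2-en-1-yl]furan-2(5H)-one | O=C/C(C)=C/C[C@H]1OC(=O)C(OC(C)=O)=C1C | intermediate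
13 | allyltributylstannane | C=CC[Sn](CCCC)(CCCC)CCCC | starting material
14 | (5R)-3-acetoxy-4-methyl-5-[(2E,4S)-3-methyl-4-(tributylstannyloxy)hepta-2,6-dien-1-yl]furan-2(5H)-one | C=CC[C@H](O[Sn](CCCC)(CCCC)CCCC)/C(C)=C/C[C@H]1OC(=O)C(OC(C)=O)=C1C | intermediate
15 | (5R)-3-acetoxy-5-[(2E,4S)-4-hydroxy-3-methylhepta-2,6-dien-1-yl]-4-methylfuran-2(5H)-one | C=CC[C@H](O)/C(C)=C/C[C@H]1OC(=O)C(OC(C)=O)=C1C | intermediate
16 | 2-methyl-2-butene | CC=C(C)C | starting material
17 | (5R)-3-acetoxy-5-[(2E,4S)-4-hydroxy-3,7-dimethylocta-2,6-dien-1-yl]-4-methylfuran-2(5H)-one | CC(C)=CC[C@H](O)/C(C)=C/C[C@H]1OC(=O)C(OC(C)=O)=C1C | intermediate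
18 | angelic acid, (2Z)-2-methylbut-2-enoic acid | C/C=C(/C)C(O)=O | starting material
19 | (5R)-3-acetoxy-5-[(2E,4S)-3,7-dimethyl-4-{[(2Z)-2-methylbut-2-enoyl]oxy}octa-2,6-dien-1-yl]-4-methylfuran-2(5H)-one | C/C=C(/C)C(=O)O[C@@H](CC=C(C)C)/C(C)=C/C[C@H]1OC(=O)C(OC(C)=O)=C1C | intermediate
20 | chloro(methyl)aluminium alkoxide of 21 at the C5 oxygen | C/C=C(/C)C(=O)O[C@@H](CC=C(C)C)/C(C)=C1\C[C@@H](O[Al](C)Cl)C(C)=C(OC(C)=O)C1=O | intermediate
21 | (4R,6E)-2-acetoxy-4-hydroxy-3-methyl-6-{(3S)-6-methyl-3-[(2Z)-2-methylbut-2-enoyloxy]hept-5-en-2-ylidene}cyclohex-2-en-1-one | C/C=C(/C)C(=O)O[C@@H](CC=C(C)C)/C(C)=C1\C[C@@H](O)C(C)=C(OC(C)=O)C1=O | target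

**Count**
Total steps: 8. Longest linear sequence: 8 (steps 1–8 from 1).

**Steps most likely to fail, with fallbacks**

Step 8. The lactone carbonyl may be too weak an electrophile for a trisubstituted alkene. The Lewis acid may instead ionise the allylic angelate or turn the butenolide into an aluminium furanolate (loss of the C5 configuration), and the β,γ‑unsaturated or the Z isomer may form. The fallback sets out from 19 and comes back at 21. The enol acetate of 19 is cleaved selectively with N2H4·HOAc (DMF, 0 °C) to the free 3‑hydroxybutenolide F1. F1 is treated with Me2AlCl (2.2 equiv, CH2Cl2, −78 → 0 °C), which deprotonates the enol and binds the enolate oxygen and the lactone carbonyl in a five‑membered chelate. The carbonyl is then activated from within the molecule, the keto tautomer is blocked, and the same 1,6‑acyl transfer ends in the bis‑aluminium diosphenolate F2, a much deeper sink than 20. Tartrate work‑up frees the 3‑O‑deacetyl compound F3, whose acidic diosphenol hydroxyl is acetylated in the presence of the secondary alcohol (Ac2O 1.05 equiv, NaHCO3, MeCN, 0 °C) to give 21.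

Step 2. The acetoxyacetate enolate can undergo acyl migration, the acetate methyl can close the wrong way and expel the chiral alkoxide, and C5 can epimerise. The fallback sets out from the alkoxide 4 and comes back at 8. 4 is quenched with acetyl chloride instead of 3 to give methyl (2R)-2-acetoxypent-4-enoate F4. Its only enolate (LiN(SiMe3)2, THF, −78 °C, then acid work‑up) closes to (5R)-5-allyl-4-hydroxyfuran-2(5H)-one F5. The C3 oxygen is then introduced by oxidation rather than carried through the Claisen step: α‑acetoxylation of the 1,3‑dicarbonyl with Pb(OAc)4 (benzene, 10 °C) gives (5R)-3-acetoxy-5-allyl-4-hydroxyfuran-2(5H)-one F6. Sulfonylation (TsCl, i‑Pr2NEt, CH2Cl2, −20 °C) returns to 8.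

Step 7. The hindered allylic alcohol may acylate slowly, and forcing conditions risk angelate→tiglate isomerisation and epimerisation of the butenolide. The fallback sets out from 12 and comes back at 19. Keck allylation of 12 with (R)-BINOL in place of (S)-BINOL gives, through the tributylstannyl ether F7, the C8‑epimeric alcohol F8. Cross‑metathesis with 16 as in step 6 gives the C8‑epimeric prenyl alcohol F9. Mitsunobu esterification of F9 with angelic acid 18 (PPh3, diisopropyl azodicarboxylate, toluene, 0 °C) forms the ester by SN2 displacement at C8 with inversion. The acid is never turned into an acylating species and no base meets the butenolide; the product is 19.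

**Further compounds**
F1 | step 8 | (5R)-5-[(2E,4S)-3,7-dimethyl-4-{[(2Z)-2-methylbut-2-enoyl]oxy}octa-2,6-dien-1-yl]-3-hydroxy-4-methylfuran-2(5H)-one | C/C=C(/C)C(=O)O[C@@H](CC=C(C)C)/C(C)=C/C[C@H]1OC(=O)C(O)=C1C
F2 | step 8 | bis[chloro(methyl)aluminium] derivative of F3 at the C3 and C5 oxygens | C/C=C(/C)C(=O)O[C@@H](CC=C(C)C)/C(C)=C1\C[C@@H](O[Al](C)Cl)C(C)=C(O[Al](C)Cl)C1=O
F3 | step 8 | (4R,6E)-2,4-dihydroxy-3-methyl-6-{(3S)-6-methyl-3-[(2Z)-2-methylbut-2-enoyloxy]hept-5-en-2-ylidene}cyclohex-2-en-1-one | C/C=C(/C)C(=O)O[C@@H](CC=C(C)C)/C(C)=C1\C[C@@H](O)C(C)=C(O)C1=O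
F4 | step 2 | methyl (2R)-2-acetoxypent-4-enoate | COC(=O)[C@@H](CC=C)OC(C)=O
F5 | step 2 | (5R)-5-allyl-4-hydroxyfuran-2(5H)-one | C=CC[C@H]1OC(=O)C=C1O
F6 | step 2 | (5R)-3-acetoxy-5-allyl-4-hydroxyfuran-2(5H)-one | C=CC[C@H]1OC(=O)C(OC(C)=O)=C1O
F7 | step 7 | (5R)-3-acetoxy-4-methyl-5-[(2E,4R)-3-methyl-4-(tributylstannyloxy)hepta-2,6-dien-1-yl]furan-2(5H)-one | C=CC[C@@H](O[Sn](CCCC)(CCCC)CCCC)/C(C)=C/C[C@H]1OC(=O)C(OC(C)=O)=C1C
F8 | step 7 | (5R)-3-acetoxy-5-[(2E,4R)-4-hydroxy-3-methylhepta-2,6-dien-1-yl]-4-methylfuran-2(5H)-one | C=CC[C@@H](O)/C(C)=C/C[C@H]1OC(=O)C(OC(C)=O)=C1C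
F9 | step 7 | (5R)-3-acetoxy-5-[(2E,4R)-4-hydroxy-3,7-dimethylocta-2,6-dien-1-yl]-4-methylfuran-2(5H)-one | CC(C)=CC[C@@H](O)/C(C)=C/C[C@H]1OC(=O)C(OC(C)=O)=C1C
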